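**Retrosynthetic overview**
- The ten-membered carbocycle is closed last, at C1=C10, by ring-closing metathesis of a terminal vinyl group onto a 2-substituted acrylate. The ring-cis olefin that ten-membered rings prefer is the required enoate geometry.
- Key disconnection: the lactone C6–O bond together with the C15–O bond. A palladium-catalysed 1,4-hydroxy-lactonisation of an open-chain diene acid forms the γ-lactone and sets C6, the C4=C5 geometry and the C15 hydroxyl in one step.
- C7–C8: an indium Barbier reaction between a (Z)-2-(bromomethyl)trienoate and an α-hydroxy aldehyde sets C7 and C8 relative to C9.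
- C9 comes from a Morita–Baylis–Hillman adduct of acrolein, resolved by Sharpless kinetic resolution. The acetate and isobutyrate are introduced directly, so no protecting group is carried except the tert-butyl ester.
- Order of ring formation: γ-lactone first (C–O), ten-membered ring second (C=C).

Convention: locants C1–C15 are germacrane-type locants of the target (C6 lactone carbinol, C7 ring-fusion CH, C8 isobutyrate carbon, C9 acetate carbon, C10 ester-bearing olefin carbon, C11–C13 α-methylene lactone, C14 ester carbon, C15 hydroxymethyl). The SMILES is taken at face value: 6R,7S,8S,9S, trans-fused lactone, both ring double bonds with the ring carbons cis (E by CIP).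

**Route**

Step 1
Reactants: 1 hex-5-enal; 2 formaldehyde
Product: 3 2-methylidenehex-5-enal
Conditions: 37% aq. HCHO, pyrrolidine (10 mol%), 4-(dimethylamino)benzoic acid (10 mol%), iPrOH, 45 °C
Reagents that add atoms: none
Why: organocatalytic α-methylenation (Mannich condensation–elimination through the enamine) is a dependable reaction of unbranched aldehydes and forms no stereocentre.

Step 2
Reactants: 3 2-methylidenehex-5-enal; 4 (triphenyl-λ5-phosphanylidene)acetaldehyde
Product: 5 (2E)-4-methylideneocta-2,7-dienal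
Conditions: toluene, 80 °C
Reagents that add atoms: none
Why: Wittig olefination with the stabilised formyl ylide gives the (E)-enal, and the more conjugated product is less electrophilic than 3, so a second homologation is slow.

Step 3
Reactants: 5 (2E)-4-methylideneocta-2,7-dienal; 6 tert-butyl prop-2-enoate
Product: 7 tert-butyl (4E)-3-hydroxy-2,6-dimethylidenedeca-4,9-dienoate (racemic)
Conditions: DABCO (1 equiv), 1,4-dioxane/H2O 1:1, rt, 3 d
Reagents that add atoms: none
Why: Morita–Baylis–Hillman reaction (1,2-addition of the amine–acrylate zwitterion to the aldehyde); the racemic carbinol centre is erased in step 4.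

Step 4
Reactants: 7 tert-butyl (4E)-3-hydroxy-2,6-dimethylidenedeca-4,9-dienoate
Product: 8 tert-butyl (2Z,4E)-2-(bromomethyl)-6-methylidenedeca-2,4,9-trienoate
Conditions: NBS, Me2S, CH2Cl2, −20 to 0 °C
Reagents that add atoms: N-bromosuccinimide, O=C1CCC(=O)N1Br
Why: SN2′ bromination of the Morita–Baylis–Hillman alcohol through its alkoxysulfonium salt (Corey–Kim type) gives the thermodynamically favoured (2Z)-2-(bromomethyl)alkenoate.

Step 5
Reactants: 9 prop-2-enal; 10 methyl prop-2-enoate
Product: 11 methyl 3-hydroxy-2-methylidenepent-4-enoate (racemic)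
Conditions: DABCO (10 mol%), methyl acrylate (3 equiv, neat), slow addition of 9, 0 °C to rt
Reagents that add atoms: none
Why: Morita–Baylis–Hillman reaction with acrolein as the aldehyde partner gives the known divinyl carbinol.

Step 6
Reactants: 11 methyl 3-hydroxy-2-methylidenepent-4-enoate
Product: 12 methyl (3R)-3-hydroxy-2-methylidenepent-4-enoate
Conditions: Ti(OiPr)4 (15 mol%), D-(−)-diisopropyl tartrate (18 mol%), tBuOOH (0.6 equiv), 4 Å MS, CH2Cl2, −20 °C, stopped at about 55% conversion
Reagents that add atoms: none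
Why: Sharpless kinetic resolution: with the D-tartrate the (3S)-alcohol is epoxidised at its vinyl group and (3R)-12 is recovered, while the electron-poor acrylate double bond is inert; this fixes C9.

Step 7
Reactants: 12 methyl (3R)-3-hydroxy-2-methylidenepent-4-enoate
Product: 13 methyl (3S)-3-hydroxy-2-methylidene-4-oxobutanoate
Conditions: O3, CH2Cl2/MeOH, −78 °C (Sudan Red end point); Me2S, −78 °C to rt; used crude at once
Reagents that add atoms: ozone, [O-][O+]=O
Why: ozonolysis is chemoselective for the electron-rich vinyl group over the acrylate double bond and does not touch the carbinol centre (the descriptor changes from R to S by CIP only).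

Step 8
Reactants: 8 tert-butyl (2Z,4E)-2-(bromomethyl)-6-methylidenedeca-2,4,9-trienoate; 13 methyl (3S)-3-hydroxy-2-methylidene-4-oxobutanoate
Product: 14 1-tert-butyl 7-methyl (3R,4S,5S)-4,5-dihydroxy-2,6-dimethylidene-3-[(1E)-3-methylidenehepta-1,6-dien-1-yl]heptanedioate
Conditions: In powder (1.5 equiv), THF/H2O 1:1, rt
Reagents that add atoms: none
Why: indium-mediated Barbier 2-(alkoxycarbonyl)allylation in water: the ester-chelated allylindium reacts at its γ-carbon (C7) through a chair six-membered transition state with the γ-substituent of the (Z)-reagent axial, giving the 7,8-syn adduct, and the free α-hydroxyl of 13 chelates indium (Cram chelate) so that C8 forms threo to C9.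

Step 9
Reactants: 14 1-tert-butyl 7-methyl (3R,4S,5S)-4,5-dihydroxy-2,6-dimethylidene-3-[(1E)-3-methylidenehepta-1,6-dien-1-yl]heptanedioate
Product: 16 1-tert-butyl 7-methyl (3R,4S,5S)-5-acetyloxy-2,6-dimethylidene-3-[(1E)-3-methylidenehepta-1,6-dien-1-yl]-4-[(2-methylpropanoyl)oxy]heptanedioate, via C5 monoacetate 15 (not isolated)
Conditions: AcCl (1.05 equiv), 2,4,6-collidine, CH2Cl2, −78 °C; then iPrCOCl (3 equiv), pyridine, 0 °C to rt
Reagents that add atoms: acetyl chloride, CC(=O)Cl; 2-methylpropanoyl chloride, CC(C)C(=O)Cl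
Why: site-selective esterification: the C9 hydroxyl sits next to a flat sp2 carbon and is acetylated first, the C8 hydroxyl next to the fully branched C7 reacts only afterwards with excess isobutyryl chloride, and doing both in one pot without a nucleophilic amine catalyst limits 1,2-acyl migration and SN2′ side reactions.

Step 10
Reactants: 16 1-tert-butyl 7-methyl (3R,4S,5S)-5-acetyloxy-2,6-dimethylidene-3-[(1E)-3-methylidenehepta-1,6-dien-1-yl]-4-[(2-methylpropanoyl)oxy]heptanedioate
Product: 18 (3R,4S,5S)-5-acetyloxy-6-(methoxycarbonyl)-2-methylidene-3-[(1E)-3-methylidenehepta-1,6-dien-1-yl]-4-[(2-methylpropanoyl)oxy]hept-6-enoic acid, via trimethylsilyl ester 17 (not isolated)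
Conditions: TMSOTf (2 equiv), 2,6-lutidine (3 equiv), CH2Cl2, 0 °C; aq. NH4Cl work-up
Reagents that add atoms: none
Why: silyl-triflate-mediated tert-butyl ester cleavage (O-silylation, loss of the tert-butyl cation as isobutene) is buffered by lutidine, so the diene, the allylic acetate and the other esters survive, and the silyl ester hydrolyses on work-up.

Step 11
Reactants: 18 (3R,4S,5S)-5-acetyloxy-6-(methoxycarbonyl)-2-methylidene-3-[(1E)-3-methylidenehepta-1,6-dien-1-yl]-4-[(2-methylpropanoyl)oxy]hept-6-enoic acid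
Product: 20 methyl (3S,4S)-3-acetyloxy-4-[(2R,3S)-2-[(1E)-2-(hydroxymethyl)hexa-1,5-dien-1-yl]-4-methylidene-5-oxooxolan-3-yl]-2-methylidene-4-[(2-methylpropanoyl)oxy]butanoate, via C15 trifluoroacetate 19 (not isolated)
Conditions: Pd(OCOCF3)2 (10 mol%), 1,4-benzoquinone (2 equiv), LiOCOCF3 (5 equiv), CF3CO2H (2 equiv), acetone, 25 °C; then NaHCO3, MeOH/H2O, 0 °C
Reagents that add atoms: lithium trifluoroacetate, [Li+].[O-]C(=O)C(F)(F)F
Why: Proposed new method: divalent palladium binds the 2-substituted 1,3-diene and the tethered acrylic carboxylate adds anti to the metal at C6 (5-exo) to give an η3-allylpalladium over C5–C4–C15; since this acyloxypalladation is reversible in acid, the more stable trans-4,5-disubstituted lactone (6R, with C5 and C8 on opposite faces) should accumulate, the syn-allyl geometry places C6 cis to C3, and benzoquinone-assisted attack of trifluoroacetate at the unhindered primary terminus C15 releases zerovalent palladium (reoxidised by benzoquinone) and the (E)-allylic trifluoroacetate 19, which the bicarbonate/methanol work-up cleaves to the alcohol without touching acetate or isobutyrate; the closest known reaction type is the Bäckvall palladium-catalysed 1,4-acyloxy-lactonisation and 1,4-acetoxy-trifluoroacetoxylation of conjugated (mostly cyclic) dienes, which to my knowledge has not been shown on an acyclic 1,3-disubstituted diene carrying an α-methylene acid, as a net hydroxy-lactonisation, or with control of a new stereocentre by a neighbouring one.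

Step 12
Reactants: 20 methyl (3S,4S)-3-acetyloxy-4-[(2R,3S)-2-[(1E)-2-(hydroxymethyl)hexa-1,5-dien-1-yl]-4-methylidene-5-oxooxolan-3-yl]-2-methylidene-4-[(2-methylpropanoyl)oxy]butanoate
Product: 21 methyl (3aS,4S,5S,6E,10E,11aR)-5-acetyloxy-10-(hydroxymethyl)-3-methylidene-4-[(2-methylpropanoyl)oxy]-2-oxo-2,3,3a,4,5,8,9,11a-octahydrocyclodeca[b]furan-6-carboxylate (CNP0242134.2)
Conditions: second-generation Hoveyda–Grubbs catalyst RuCl2(H2IMes)(=CH-C6H4-2-OiPr) (15 mol%), toluene (1 mM), 80 °C
Reagents that add atoms: none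
Why: ring-closing metathesis of the terminal vinyl group onto the 1,1-disubstituted acrylate; ten-membered carbocycles close to the ring-cis olefin, here the required (E)-enoate, the trans-lactone and the cis C4=C5 bond pre-organise the chain, and no stereocentre is touched.

**Compound list**

1 | hex-5-enal | C=CCCCC=O | starting material
2 | formaldehyde | C=O | starting material
3 | 2-methylidenehex-5-enal | C=CCCC(=C)C=O | intermediate
4 | (triphenyl-λ5-phosphanylidene)acetaldehyde | O=CC=P(c1ccccc1)(c1ccccc1)c1ccccc1 | starting material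
5 | (2E)-4-methylideneocta-2,7-dienal | C=CCCC(=C)/C=C/C=O | intermediate
6 | tert-butyl prop-2-enoate | C=CC(=O)OC(C)(C)C | starting material
7 | tert-butyl (4E)-3-hydroxy-2,6-dimethylidenedeca-4,9-dienoate (racemic) | C=CCCC(=C)/C=C/C(O)C(=C)C(=O)OC(C)(C)C | intermediate
8 | tert-butyl (2Z,4E)-2-(bromomethyl)-6-methylidenedeca-2,4,9-trienoate | BrC/C(C(=O)OC(C)(C)C)=C\C=C\C(=C)CCC=C | intermediate
9 | prop-2-enal | C=CC=O | starting material
10 | methyl prop-2-enoate | C=CC(=O)OC | starting material
11 | methyl 3-hydroxy-2-methylidenepent-4-enoate (racemic) | C=CC(O)C(=C)C(=O)OC | intermediate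
12 | methyl (3R)-3-hydroxy-2-methylidenepent-4-enoate | C=C[C@@H](O)C(=C)C(=O)OC | intermediate
13 | methyl (3S)-3-hydroxy-2-methylidene-4-oxobutanoate | O=C[C@@H](O)C(=C)C(=O)OC | intermediate
14 | 1-tert-butyl 7-methyl (3R,4S,5S)-4,5-dihydroxy-2,6-dimethylidene-3-[(1E)-3-methylidenehepta-1,6-dien-1-yl]heptanedioate | C=C(C(=O)OC)[C@H](O)[C@@H](O)[C@@H](C(=C)C(=O)OC(C)(C)C)/C=C/C(=C)CCC=C | intermediate
15 | 1-tert-butyl 7-methyl (3R,4S,5S)-5-acetyloxy-4-hydroxy-2,6-dimethylidene-3-[(1E)-3-methylidenehepta-1,6-dien-1-yl]heptanedioate | C=C(C(=O)OC)[C@H](OC(C)=O)[C@@H](O)[C@@H](C(=C)C(=O)OC(C)(C)C)/C=C/C(=C)CCC=C | intermediate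
16 | 1-tert-butyl 7-methyl (3R,4S,5S)-5-acetyloxy-2,6-dimethylidene-3-[(1E)-3-methylidenehepta-1,6-dien-1-yl]-4-[(2-methylpropanoyl)oxy]heptanedioate | C=C(C(=O)OC)[C@H](OC(C)=O)[C@@H](OC(=O)C(C)C)[C@@H](C(=C)C(=O)OC(C)(C)C)/C=C/C(=C)CCC=C | intermediate
17 | 7-methyl 1-trimethylsilyl (3R,4S,5S)-5-acetyloxy-2,6-dimethylidene-3-[(1E)-3-methylidenehepta-1,6-dien-1-yl]-4-[(2-methylpropanoyl)oxy]heptanedioate | C=C(C(=O)OC)[C@H](OC(C)=O)[C@@H](OC(=O)C(C)C)[C@@H](C(=C)C(=O)O[Si](C)(C)C)/C=C/C(=C)CCC=C | intermediate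
18 | (3R,4S,5S)-5-acetyloxy-6-(methoxycarbonyl)-2-methylidene-3-[(1E)-3-methylidenehepta-1,6-dien-1-yl]-4-[(2-methylpropanoyl)oxy]hept-6-enoic acid | C=C(C(=O)OC)[C@H](OC(C)=O)[C@@H](OC(=O)C(C)C)[C@@H](C(=C)C(=O)O)/C=C/C(=C)CCC=C | intermediate
19 | methyl (3S,4S)-3-acetyloxy-2-methylidene-4-[(2-methylpropanoyl)oxy]-4-[(2R,3S)-4-methylidene-5-oxo-2-[(1E)-2-[(trifluoroacetyl)oxymethyl]hexa-1,5-dien-1-yl]oxolan-3-yl]butanoate | C=C1C(=O)O[C@H](/C=C(/COC(=O)C(F)(F)F)CCC=C)[C@H]1[C@H](OC(=O)C(C)C)[C@@H](OC(C)=O)C(=C)C(=O)OC | intermediate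
20 | methyl (3S,4S)-3-acetyloxy-4-[(2R,3S)-2-[(1E)-2-(hydroxymethyl)hexa-1,5-dien-1-yl]-4-methylidene-5-oxooxolan-3-yl]-2-methylidene-4-[(2-methylpropanoyl)oxy]butanoate | C=C1C(=O)O[C@H](/C=C(/CO)CCC=C)[C@H]1[C@H](OC(=O)C(C)C)[C@@H](OC(C)=O)C(=C)C(=O)OC | intermediate
21 | methyl (3aS,4S,5S,6E,10E,11aR)-5-acetyloxy-10-(hydroxymethyl)-3-methylidene-4-[(2-methylpropanoyl)oxy]-2-oxo-2,3,3a,4,5,8,9,11a-octahydrocyclodeca[b]furan-6-carboxylate | C=C1C(=O)O[C@@H]2/C=C(/CO)CC/C=C(/C(=O)OC)[C@H](OC(C)=O)[C@@H](OC(=O)C(C)C)[C@@H]12 | target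

**Step count and risks**

Total steps: 12 (fragment one: steps 1–4; fragment two: steps 5–7; union and endgame: steps 8–12). Longest linear sequence: 9 steps (1–4, then 8–12).

The three steps most likely to fail:

**Step 11 (the proposed hydroxy-lactonisation).** Risks: C6 epimers, E/Z mixture at C4=C5, 1,2- instead of 1,4-addition. The fallback uses known chemistry, sets out from 18 and comes back at 20. mCPBA (1.0 equiv, NaHCO3, CH2Cl2, 0 °C) epoxidises the 1,1-disubstituted, most nucleophilic diene terminus to the vinyl epoxide (3R,4S,5S)-5-acetyloxy-3-{(1E)-2-[2-(but-3-en-1-yl)oxiran-2-yl]ethenyl}-6-(methoxycarbonyl)-2-methylidene-4-[(2-methylpropanoyl)oxy]hept-6-enoic acid F1 (both oxirane epimers). Pd(PPh3)4 (5 mol%, THF, 0 °C; zerovalent palladium) then ionises the vinyl epoxide, and the internal carboxylic acid closes on C6 (Tsuji–Trost 1,4-opening of a vinyl epoxide by a carboxylate). This gives 20 with the C15 hydroxyl already free.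

**Step 12 (ring-closing metathesis).** Risks: strain of the ten-membered ring, a trisubstituted enoate as the new olefin, and competing closure onto the α-methylene lactone to an eight-membered ring. The fallback closes the ring through the C7–C8 bond by an intramolecular Barbier allylation, with C1=C10 made beforehand by cross-metathesis. It sets out from 13 and 3 and comes back at 21.
- 13 is acetalised (HC(OMe)3, MeOH, PPTS) to methyl (3S)-3-hydroxy-4,4-dimethoxy-2-methylidenebutanoate F2.
- Cross-metathesis of F2 (3 equiv) with 3 (second-generation Hoveyda–Grubbs catalyst, CH2Cl2, 40 °C) gives methyl (2E)-2-[(1S)-1-hydroxy-2,2-dimethoxyethyl]-6-methylidene-7-oxohept-2-enoate F3.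
- Wittig reaction with 4 gives methyl (2E,7E)-2-[(1S)-1-hydroxy-2,2-dimethoxyethyl]-6-methylidene-9-oxonona-2,7-dienoate F4.
- Morita–Baylis–Hillman reaction with 6 gives 1-tert-butyl 11-methyl (4E,9E)-3-hydroxy-10-[(1S)-1-hydroxy-2,2-dimethoxyethyl]-2,6-dimethylideneundeca-4,9-dienedioate F5 (C3 epimers).
- NBS/Me2S at −40 °C converts the doubly allylic hydroxyl selectively into 1-tert-butyl 11-methyl (2Z,4E,9E)-2-(bromomethyl)-10-[(1S)-1-hydroxy-2,2-dimethoxyethyl]-6-methylideneundeca-2,4,9-trienedioate F6.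
- Aqueous acid (acetal hydrolysis) and then indium in THF/H2O at high dilution close the ten-membered ring to methyl (1E,6E,8R,9S,10S)-8-(3-tert-butoxy-3-oxoprop-1-en-2-yl)-9,10-dihydroxy-5-methylidenecyclodeca-1,6-diene-1-carboxylate F7.
- Acylation as in step 9 gives the 10-acetate 9-isobutyrate of F7, macrocyclic diester F9, by way of the 10-monoacetate of F7, macrocyclic monoacetate F8.
- Ester cleavage as in step 10 gives the free acrylic acid corresponding to F9, macrocyclic diene acid F11, by way of its trimethylsilyl ester, macrocyclic silyl ester F10.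
- The hydroxy-lactonisation of step 11, now on a ring-constrained diene, gives 21 by way of the 15-O-trifluoroacetate of 21, macrocyclic trifluoroacetate F12.

**Step 8 (Barbier union).** Risks: the free α-hydroxy aldehyde 13 is labile, chelation control may be incomplete, the trienyl indium may react at a remote position, and the diol 14 then needs the site-selective acylation of step 9.

**Further compounds**

F1 | step 11 | (3R,4S,5S)-5-acetyloxy-3-{(1E)-2-[2-(but-3-en-1-yl)oxiran-2-yl]ethenyl}-6-(methoxycarbonyl)-2-methylidene-4-[(2-methylpropanoyl)oxy]hept-6-enoic acid (both oxirane epimers) | C=C(C(=O)OC)[C@H](OC(C)=O)[C@@H](OC(=O)C(C)C)[C@@H](C(=C)C(=O)O)/C=C/C1(CCC=C)CO1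
F2 | step 12 | methyl (3S)-3-hydroxy-4,4-dimethoxy-2-methylidenebutanoate | COC(OC)[C@@H](O)C(=C)C(=O)OC
F3 | step 12 | methyl (2E)-2-[(1S)-1-hydroxy-2,2-dimethoxyethyl]-6-methylidene-7-oxohept-2-enoate | O=CC(=C)CC/C=C(/C(=O)OC)[C@H](O)C(OC)OC
F4 | step 12 | methyl (2E,7E)-2-[(1S)-1-hydroxy-2,2-dimethoxyethyl]-6-methylidene-9-oxonona-2,7-dienoate | O=C/C=C/C(=C)CC/C=C(/C(=O)OC)[C@H](O)C(OC)OC
F5 | step 12 | 1-tert-butyl 11-methyl (4E,9E)-3-hydroxy-10-[(1S)-1-hydroxy-2,2-dimethoxyethyl]-2,6-dimethylideneundeca-4,9-dienedioate (C3 epimers) | CC(C)(C)OC(=O)C(=C)C(O)/C=C/C(=C)CC/C=C(/C(=O)OC)[C@H](O)C(OC)OC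
F6 | step 12 | 1-tert-butyl 11-methyl (2Z,4E,9E)-2-(bromomethyl)-10-[(1S)-1-hydroxy-2,2-dimethoxyethyl]-6-methylideneundeca-2,4,9-trienedioate | BrC/C(C(=O)OC(C)(C)C)=C\C=C\C(=C)CC/C=C(/C(=O)OC)[C@H](O)C(OC)OC
F7 | step 12 | methyl (1E,6E,8R,9S,10S)-8-(3-tert-butoxy-3-oxoprop-1-en-2-yl)-9,10-dihydroxy-5-methylidenecyclodeca-1,6-diene-1-carboxylate | C=C(C(=O)OC(C)(C)C)[C@H]1/C=C/C(=C)CC/C=C(/C(=O)OC)[C@H](O)[C@H]1O
F8 | step 12 | macrocyclic monoacetate (10-O-acetyl derivative of F7) | C=C(C(=O)OC(C)(C)C)[C@H]1/C=C/C(=C)CC/C=C(/C(=O)OC)[C@H](OC(C)=O)[C@H]1O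
F9 | step 12 | macrocyclic diester (10-O-acetyl 9-O-(2-methylpropanoyl) derivative of F7) | C=C(C(=O)OC(C)(C)C)[C@H]1/C=C/C(=C)CC/C=C(/C(=O)OC)[C@H](OC(C)=O)[C@H]1OC(=O)C(C)C
F10 | step 12 | macrocyclic silyl ester (trimethylsilyl in place of tert-butyl in F9) | C=C(C(=O)O[Si](C)(C)C)[C@H]1/C=C/C(=C)CC/C=C(/C(=O)OC)[C@H](OC(C)=O)[C@H]1OC(=O)C(C)C
F11 | step 12 | macrocyclic diene acid (free acrylic acid corresponding to F9) | C=C(C(=O)O)[C@H]1/C=C/C(=C)CC/C=C(/C(=O)OC)[C@H](OC(C)=O)[C@H]1OC(=O)C(C)C
F12 | step 12 | macrocyclic trifluoroacetate (15-O-trifluoroacetyl derivative of 21) | C=C1C(=O)O[C@@H]2/C=C(/COC(=O)C(F)(F)F)CC/C=C(/C(=O)OC)[C@H](OC(C)=O)[C@@H](OC(=O)C(C)C)[C@@H]12
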